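**Retrosynthetic overview**
1. Last operation, two rings at once: a chromium-mediated allylation of a Z-enal by a 2-(bromomethyl)enoate closes the ten-membered carbocycle (C7–C8), and the new C8 alkoxide closes the α-methylene lactone (O8–C12). The C6 angelate and the allylic bromide are made in the same flask from a vinyl oxirane.
2. The open chain comes from a Corey–Chaykovsky-type union of an α,β-epoxy aldehyde (C6) with methyl 2-(bromomethyl)acrylate (C7, C11–C13).
3. The C4–C5 oxirane (first ring made) comes from Sharpless epoxidation of a nerol-type allylic alcohol; C6 is then set next to it by Felkin–Anh addition.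
4. The C1 carbinol and the Z C9=C10 alkene come from an asymmetric Ni/Cr coupling of (Z)-3-iodobut-2-en-1-ol with the aldehyde from selective ozonolysis of neryl acetate.
5. Ring order: oxirane (step 6), an auxiliary vinyl oxirane (step 8, opened again), then carbocycle and lactone together (step 10).

Assumptions: atoms carry germacrane locants C1–C15 with the target read as a 12,8-olide; angelic anhydride and the ligand of step 3 are bought; the (S)-ligand is taken to give the 1R carbinol (otherwise its antipode is used).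

**Step 1**
Reactants: 1 but-2-yn-1-ol
Product: 3 (Z)-3-iodobut-2-en-1-ol, via cyclic alkenylalanate 2 (not isolated)
Conditions: NaAlH2(OCH2CH2OCH3)2, THF, 0 → 23 °C; then I2, −78 → 0 °C
Reagents that add atoms: iodine, II
Why: Hydroxyl-directed trans-hydroalumination of the propargylic alcohol gives the five-membered alanate, and iodinolysis with retention delivers the Z iodide (Corey-type hydroalumination–iodination); no stereocentre is formed.

**Step 2**
Reactants: 4 neryl acetate
Product: 6 (2Z)-3-methyl-6-oxohex-2-en-1-yl acetate, via ozonide 5 (not isolated)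
Conditions: O3 (1.0 equiv), CH2Cl2, pyridine (cat.), −78 °C; then Me2S, −78 → 23 °C
Reagents that add atoms: ozone, [O-][O+]=O
Why: Ozonolysis with reductive work-up; the electron-rich 6,7-alkene reacts far faster than the alkene deactivated by the allylic acetate, so the Z alkene survives.

**Step 3**
Reactants: 6 (2Z)-3-methyl-6-oxohex-2-en-1-yl acetate, 3 (Z)-3-iodobut-2-en-1-ol
Product: 7 (2Z,6R,7Z)-6,9-dihydroxy-3,7-dimethylnona-2,7-dien-1-yl acetate
Conditions: CrCl2, (S)-N-[2-(4-isopropyl-4,5-dihydro-1,3-oxazol-2-yl)-6-methylphenyl]methanesulfonamide, Et3N, THF; then NiCl2 (cat.), 6, 3, 23 °C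
Reagents that add atoms: none
Why: Asymmetric Nozaki–Hiyama–Kishi alkenylation; the alkenylchromium adds with retention of the Z geometry, and the chiral sulfonamide–chromium complex selects the aldehyde face that gives the 6R carbinol (C1 of the target).

**Step 4**
Reactants: 7 (2Z,6R,7Z)-6,9-dihydroxy-3,7-dimethylnona-2,7-dien-1-yl acetate
Product: 8 bis-TES ether acetate
Conditions: TESCl (2.5 equiv), imidazole, CH2Cl2, 0 °C
Reagents that add atoms: chlorotriethylsilane, CC[Si](Cl)(CC)CC
Why: Standard silylation of both hydroxyls; the primary TES ether is the latent C8 aldehyde and the secondary one protects C1.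

**Step 5**
Reactants: 8 bis-TES ether acetate
Product: 9 bis-TES allylic alcohol
Conditions: i-Bu2AlH (2.2 equiv), CH2Cl2, −78 °C; Rochelle salt work-up
Reagents that add atoms: none
Why: Reductive ester cleavage frees the allylic alcohol without the base or acid that would endanger the TES ethers.

**Step 6**
Reactants: 9 bis-TES allylic alcohol
Product: 10 epoxy alcohol
Conditions: Ti(Oi-Pr)4 (cat.), L-(+)-diisopropyl tartrate (cat.), t-BuOOH, 4 Å MS, CH2Cl2, −20 °C
Reagents that add atoms: tert-butyl hydroperoxide, CC(C)(C)OO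
Why: Sharpless asymmetric epoxidation; for a Z (nerol-type) allylic alcohol the L-(+)-tartrate gives the (2S,3R)-epoxy alcohol, which is the cis oxirane with C4 R and C5 S, and the silylated alkene is untouched.

**Step 7**
Reactants: 10 epoxy alcohol
Product: 11 epoxy aldehyde
Conditions: TEMPO (cat.), PhI(OAc)2, CH2Cl2, 23 °C
Reagents that add atoms: none
Why: TEMPO/PhI(OAc)2 oxidation takes the primary alcohol to the aldehyde under near-neutral conditions that keep the epoxide and both TES ethers.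

**Step 8**
Reactants: 11 epoxy aldehyde, 12 methyl 2-(bromomethyl)prop-2-enoate
Product: 14 bis-epoxide acrylate, via sulfonium bromide 13 (not isolated)
Conditions: 12, tetrahydrothiophene, CH2Cl2, 23 °C; then 11, Cs2CO3, MeCN, 0 → 23 °C
Reagents that add atoms: none
Why: Corey–Chaykovsky-type epoxidation by the allylic sulfonium ylide; Felkin–Anh attack anti to the epoxide C–O bond sets C6 as S (anti to the C5 oxygen), and the mixed C7 configuration is erased in step 10.

**Step 9**
Reactants: 14 bis-epoxide acrylate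
Product: 15 Z-enal bis-epoxide acrylate
Conditions: (COCl)2, DMSO, CH2Cl2, −78 → −40 °C; then Et3N
Reagents that add atoms: none
Why: Swern oxidation cleaves and oxidises the primary allylic TES ether directly to the aldehyde while the secondary TES ether survives at low temperature; the Z geometry is kept.

**Step 10**
Reactants: 15 Z-enal bis-epoxide acrylate
Product: 19 target CNP0191628.1, via allylic bromide angelate 16 (not isolated), via macrocyclic hydroxy ester 17 (not isolated), via silyl-protected lactone 18 (not isolated)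
Conditions: LiBr, angelic anhydride, THF, −20 → 0 °C; then CrCl2, THF/DMF, 5 mM, 23 °C; then MeOH, PPTS, 23 °C
Reagents that add atoms: angelic anhydride [(2Z)-2-methylbut-2-enoic anhydride], C/C=C(/C)C(=O)OC(=O)/C(C)=C\C
Why: Proposed new method: bromide adds SN2′ to the acrylate terminus of the vinyl oxirane (the isolated trisubstituted epoxide is inert without acid) and the released C6 alkoxide is acylated by the anhydride; divalent chromium then turns the 2-(bromomethyl)enoate into a σ-allylchromium that adds through C7 to the enal in a chair-like six-membered transition state inside the forming ring, which is expected to give the anti (7R,8S) adduct with a trans-fused lactone, and acid then closes the lactone and removes the TES group; the closest known chemistry is SN2′ halide opening of vinyl epoxides and the Nozaki–Hiyama–Kishi/Barbier macrocyclisation–lactonisation of 2-(bromomethyl)acrylates used for trans-fused germacranolides.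

**Compound list**
1 | but-2-yn-1-ol | CC#CCO | starting material
2 | sodium 2,2-bis(2-methoxyethoxy)-3-methyl-2,5-dihydro-1,2-oxaluminol-2-uide (cyclic alkenylalanate) | [Na+].CC1=CCO[Al-]1(OCCOC)OCCOC | intermediate
3 | (Z)-3-iodobut-2-en-1-ol | OC/C=C(/C)I | intermediate
4 | neryl acetate, (2Z)-3,7-dimethylocta-2,6-dien-1-yl acetate | CC(C)=CCC/C(C)=C\COC(C)=O | starting material
5 | 3-[(3Z)-5-acetoxy-3-methylpent-3-en-1-yl]-5,5-dimethyl-1,2,4-trioxolane (ozonide, ring carbon unassigned) | CC(=O)OC/C=C(/C)CCC1OOC(C)(C)O1 | intermediate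
6 | (2Z)-3-methyl-6-oxohex-2-en-1-yl acetate | CC(=O)OC/C=C(/C)CCC=O | intermediate
7 | (2Z,6R,7Z)-6,9-dihydroxy-3,7-dimethylnona-2,7-dien-1-yl acetate | OC/C=C(/C)[C@H](O)CC/C(C)=C\COC(C)=O | intermediate
8 | (2Z,6R,7Z)-3,7-dimethyl-6,9-bis(triethylsilyloxy)nona-2,7-dien-1-yl acetate | CC[Si](CC)(CC)OC/C=C(/C)[C@H](O[Si](CC)(CC)CC)CC/C(C)=C\COC(C)=O | intermediate
9 | (2Z,6R,7Z)-3,7-dimethyl-6,9-bis(triethylsilyloxy)nona-2,7-dien-1-ol | CC[Si](CC)(CC)OC/C=C(/C)[C@H](O[Si](CC)(CC)CC)CC/C(C)=C\CO | intermediate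
10 | [(2S,3R)-3-methyl-3-[(3R,4Z)-4-methyl-3,6-bis(triethylsilyloxy)hex-4-en-1-yl]oxiran-2-yl]methanol | CC[Si](CC)(CC)OC/C=C(/C)[C@H](O[Si](CC)(CC)CC)CC[C@@]1(C)O[C@H]1CO | intermediate
11 | (2R,3R)-3-methyl-3-[(3R,4Z)-4-methyl-3,6-bis(triethylsilyloxy)hex-4-en-1-yl]oxirane-2-carbaldehyde | CC[Si](CC)(CC)OC/C=C(/C)[C@H](O[Si](CC)(CC)CC)CC[C@@]1(C)O[C@H]1C=O | intermediate
12 | methyl 2-(bromomethyl)prop-2-enoate | C=C(CBr)C(=O)OC | starting material
13 | 1-[2-(methoxycarbonyl)prop-2-en-1-yl]thiolan-1-ium bromide | C=C(C[S+]1CCCC1)C(=O)OC.[Br-] | intermediate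
14 | methyl 2-[(3S)-3-{(2S,3R)-3-methyl-3-[(3R,4Z)-4-methyl-3,6-bis(triethylsilyloxy)hex-4-en-1-yl]oxiran-2-yl}oxiran-2-yl]prop-2-enoate (both epimers at the oxirane carbon bearing the acrylate, C7) | CC[Si](CC)(CC)OC/C=C(/C)[C@H](O[Si](CC)(CC)CC)CC[C@@]1(C)O[C@H]1[C@H]2OC2C(=C)C(=O)OC | intermediate
15 | methyl 2-[(3S)-3-{(2S,3R)-3-methyl-3-[(3R,4Z)-4-methyl-6-oxo-3-(triethylsilyloxy)hex-4-en-1-yl]oxiran-2-yl}oxiran-2-yl]prop-2-enoate (C7 epimers) | O=C/C=C(/C)[C@H](O[Si](CC)(CC)CC)CC[C@@]1(C)O[C@H]1[C@H]2OC2C(=C)C(=O)OC | intermediate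
16 | methyl (2Z,4S)-2-(bromomethyl)-4-[(2Z)-2-methylbut-2-enoyloxy]-4-{(2S,3R)-3-methyl-3-[(3R,4Z)-4-methyl-6-oxo-3-(triethylsilyloxy)hex-4-en-1-yl]oxiran-2-yl}but-2-enoate | O=C/C=C(/C)[C@H](O[Si](CC)(CC)CC)CC[C@@]1(C)O[C@H]1[C@@H](OC(=O)/C(C)=C\C)/C=C(\CBr)C(=O)OC | intermediate
17 | seco-ester of 18: ten-membered carbocycle with free 8-OH and C7 bearing the 1-(methoxycarbonyl)vinyl group, all configurations as in 18 (formed as its trivalent chromium alkoxide) | C=C(C(=O)OC)[C@@H]1[C@@H](O)/C=C(/C)[C@H](O[Si](CC)(CC)CC)CC[C@@]2(C)O[C@H]2[C@H]1OC(=O)/C(C)=C\C | intermediate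
18 | 1-O-triethylsilyl ether of 19 | C=C1C(=O)O[C@H]2/C=C(/C)[C@H](O[Si](CC)(CC)CC)CC[C@@]3(C)O[C@H]3[C@@H](OC(=O)/C(C)=C\C)[C@H]12 | intermediate
19 | CNP0191628.1, (1R,4R,5S,6S,7R,8S,9Z)-6-angeloyloxy-4,5-epoxy-1-hydroxygermacra-9,11(13)-dien-12,8-olide | C=C1C(=O)O[C@H]2/C=C(/C)[C@H](O)CC[C@@]3(C)O[C@H]3[C@@H](OC(=O)/C(C)=C\C)[C@H]12 | target

**Totals**
Total step count: 10. Longest linear sequence: 9 steps (4 → 19, steps 2–10).

**Three steps most likely to fail**

Step 10 (one-flask bromide opening, acylation, macrocyclisation, lactonisation). The risks are cyclisation of the C6 alkoxide before acylation, and the wrong C7/C8 diastereomer or oligomers in the chromium stage. The fallback sets out from 15 and returns at 17, and replaces halide/chromium activation by π-allyl umpolung. Pd(PPh3)4 with AcOH opens the vinyl oxirane in 1,4 fashion to the hydroxy acetate F1. Yamaguchi esterification (angelic acid, 2,4,6-trichlorobenzoyl chloride, Et3N, DMAP) gives the angelate acetate F2. Pd(PPh3)4 with InI at high dilution converts the allylic acetate through π-allylpalladium into an allylindium that closes the ring to 17, which is finished with MeOH/PPTS as in step 10.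

Step 8 (sulfonium ylide epoxidation). The risks are α versus γ attack of the ylide and modest Felkin control at C6. The fallback sets out from 11 and returns at 16, and builds the trisubstituted acrylate by olefin metathesis instead. Vinylmagnesium bromide adds to 11 (Felkin–Anh) and the alkoxide is quenched with angelic anhydride to give the allylic angelate F3. Cross-metathesis with 12 (second-generation Hoveyda–Grubbs catalyst) gives the bis-silyl bromide F4. PPTS/MeOH at 0 °C removes the primary TES group to give the primary alcohol F5, and MnO2 gives 16, which enters the chromium stage of step 10.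

Step 3 (asymmetric Ni/Cr coupling). The risk is low or reversed induction at C1 with the free hydroxyl on the iodide. The fallback sets out from 3 and 6 and returns at 8, and sets C1 by ketone reduction. TESCl converts 3 into the silyl ether F6. Ligand-free CrCl2/NiCl2 coupling with 6 gives the C1-epimeric alcohol F7. Dess–Martin periodinane gives the Z enone F8. (S)-2-Methyl-CBS-oxazaborolidine with BH3·SMe2 gives the 6R alcohol F9 (alkenyl as the large group), and TESCl gives 8.

**Further compounds**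
F1 | step 10 | methyl (2E,4S)-2-(acetoxymethyl)-4-hydroxy-4-{(2S,3R)-3-methyl-3-[(3R,4Z)-4-methyl-6-oxo-3-(triethylsilyloxy)hex-4-en-1-yl]oxiran-2-yl}but-2-enoate | O=C/C=C(/C)[C@H](O[Si](CC)(CC)CC)CC[C@@]1(C)O[C@H]1[C@@H](O)/C=C(\COC(C)=O)C(=O)OC
F2 | step 10 | methyl (2E,4S)-2-(acetoxymethyl)-4-[(2Z)-2-methylbut-2-enoyloxy]-4-{(2S,3R)-3-methyl-3-[(3R,4Z)-4-methyl-6-oxo-3-(triethylsilyloxy)hex-4-en-1-yl]oxiran-2-yl}but-2-enoate | O=C/C=C(/C)[C@H](O[Si](CC)(CC)CC)CC[C@@]1(C)O[C@H]1[C@@H](OC(=O)/C(C)=C\C)/C=C(\COC(C)=O)C(=O)OC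
F3 | step 8 | (1S)-1-{(2S,3R)-3-methyl-3-[(3R,4Z)-4-methyl-3,6-bis(triethylsilyloxy)hex-4-en-1-yl]oxiran-2-yl}prop-2-en-1-yl (2Z)-2-methylbut-2-enoate | CC[Si](CC)(CC)OC/C=C(/C)[C@H](O[Si](CC)(CC)CC)CC[C@@]1(C)O[C@H]1[C@@H](OC(=O)/C(C)=C\C)C=C
F4 | step 8 | methyl (2Z,4S)-2-(bromomethyl)-4-[(2Z)-2-methylbut-2-enoyloxy]-4-{(2S,3R)-3-methyl-3-[(3R,4Z)-4-methyl-3,6-bis(triethylsilyloxy)hex-4-en-1-yl]oxiran-2-yl}but-2-enoate | CC[Si](CC)(CC)OC/C=C(/C)[C@H](O[Si](CC)(CC)CC)CC[C@@]1(C)O[C@H]1[C@@H](OC(=O)/C(C)=C\C)/C=C(\CBr)C(=O)OC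
F5 | step 8 | methyl (2Z,4S)-2-(bromomethyl)-4-{(2S,3R)-3-[(3R,4Z)-6-hydroxy-4-methyl-3-(triethylsilyloxy)hex-4-en-1-yl]-3-methyloxiran-2-yl}-4-[(2Z)-2-methylbut-2-enoyloxy]but-2-enoate | OC/C=C(/C)[C@H](O[Si](CC)(CC)CC)CC[C@@]1(C)O[C@H]1[C@@H](OC(=O)/C(C)=C\C)/C=C(\CBr)C(=O)OC
F6 | step 3 | triethyl{[(2Z)-3-iodobut-2-en-1-yl]oxy}silane | CC[Si](CC)(CC)OC/C=C(/C)I
F7 | step 3 | (2Z,7Z)-6-hydroxy-3,7-dimethyl-9-(triethylsilyloxy)nona-2,7-dien-1-yl acetate (both C6 epimers) | CC[Si](CC)(CC)OC/C=C(/C)C(O)CC/C(C)=C\COC(C)=O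
F8 | step 3 | (2Z,7Z)-3,7-dimethyl-6-oxo-9-(triethylsilyloxy)nona-2,7-dien-1-yl acetate | CC[Si](CC)(CC)OC/C=C(/C)C(=O)CC/C(C)=C\COC(C)=O
F9 | step 3 | (2Z,6R,7Z)-6-hydroxy-3,7-dimethyl-9-(triethylsilyloxy)nona-2,7-dien-1-yl acetate | CC[Si](CC)(CC)OC/C=C(/C)[C@H](O)CC/C(C)=C\COC(C)=O
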